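# Proposed synthesis of 7-{[(1R,4aS,8aS)-2,5,5,8a-tetramethyl-6-oxo-1,4,4a,5,6,7,8,8a-octahydronaphthalen-1-yl]methoxy}-2H-chromen-2-one (22)

## Analysis of the target

The target 22 is a bicyclic sesquiterpene ketone of the drimane type whose C11 oxygen is etherified with the 7-hydroxyl of coumarin. Drimane numbering is used throughout: ring A is C1–C5 plus C10, with the ketone at C3 and the gem-dimethyl group at C4; ring B is C5–C10, with the C7=C8 double bond and a methyl on C8; C11 is the OCH2 carbon on C9. There are three contiguous stereocentres, C5 (S), C10 (S) and C9 (R). H5, the angular methyl on C10 and H9 lie on one face, so the decalin is cis-fused and C11 is trans to the angular methyl, on the concave side of the bicycle next to C1. The C7=C8 alkene can slip to the tetrasubstituted C8=C9 position under strong acid, the C3 ketone is enolisable towards C2, and the coumarin lactone does not survive hydroxide, hydride or organomagnesium reagents, so it is attached late. The hard points are the quaternary C10 between two stereocentres and, above all, C9, whose carbon substituent sits on the more hindered face. The strategy rests on the vicinal pair C10–CH3 and C9–C11 on a ring that can carry oxygen at C8. This is the pattern left by conjugate addition of methyl to a C8(=O)–C9=C10 enone and capture of the C8–C9 enolate by a one-carbon electrophile. The C8 oxygen then serves to bring in the C8 methyl and to fix the double bond at C7=C8, and the enone needed has C5 as its only stereocentre.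

## Retrosynthetic reasoning

**22 to 21.** The two C3–O bonds of a dioxolane are the last to be cut. The C3 ketone has to stay masked through dissolving-metal reduction, amine catalysis, cuprate, enolate and Grignard chemistry, so ketal 21 is the direct precursor. The forward step must hydrolyse a hindered ketal without moving the C7=C8 double bond.

**21 to 19 and 20.** The C11–O ether bond is cut because C11 is not stereogenic and umbelliferone 20 is commercial. This keeps the lactone out of all organometallic steps. The forward reaction has to etherify a β-branched primary alcohol, 19, with a phenol under neutral conditions.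

**19 to 17.** The C9–H and C11–O bonds are removed together, which leads to the exocyclic diene 17. The cut is made here because C9 is a problem of facial access. A reagent that adds to a trigonal C9 in this cis-fused system should come from the convex face, the face of H5 and the angular methyl. C11 therefore has to be in place first and hydrogen has to arrive last. The forward reaction must be an anti-Markovnikov, syn hydration that touches only the 1,1-disubstituted alkene.

**17 to 16 to 14.** The C8–CH3 bond is cut to give dienyl triflate 16, and the C8–O bond of 16 is traced to the ketone of α-methylene ketone 14. In 14 only C7 can enolise, since C9 is trigonal and C10 is quaternary. The position of the ring double bond is therefore fixed by structure and not by selectivity.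

**14 to 12.** The C9=C11 double bond is traced back to the C11–O bond and the C9–H bond of β-hydroxy ketone 12. The forward step is a β-elimination that erases C9, so either C9 epimer of 12 serves.

**12 to 9 and 10.** This is the key disconnection. The C10–CH3 and C9–C11 bonds are cut in one operation, which leads to enone 9, a methyl nucleophile and formaldehyde 10. Both bonds lie on the two carbons of the enone double bond, so one reagent sequence builds the quaternary centre and brings in C11. The forward reaction has to add methyl to C10 syn to H5 and capture the enolate at C9 before it equilibrates.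

**9 to 8.** The C5–H bond is cut and the conjugated enone is traced to its achiral β,γ-isomer 8 with the C5=C10 double bond. The forward reaction is a catalytic, enantioselective proton transfer to C5, the only absolute stereocontrol the route needs.

**8 to 7 to 6.** The C8 carbonyl and the C5=C10 alkene are the retron of a partially reduced methoxyarene. Enol ether 7 comes from aryl ether 6 by dissolving-metal reduction, and mild acid frees the ketone without conjugating it or opening the ketal.

**6 to 4 to 1, 2 and 5.** The C3 ketal is cut to ketone 4 and ethylene glycol 5. The two C4–CH3 bonds are then cut to 6-methoxy-2-tetralone 1 and iodomethane 2. The benzylic α-carbon of 1 is the most acidic position, so the gem-dimethyl group and the C3 oxygen are in place from the first step.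

## Alternatives that were turned down

**Alternative 1: intermolecular Diels–Alder reaction building ring B on ring A.**
- Disconnection: ring B is cut at C5–C6 and C9–C10. The dienophile is 2,4,4-trimethylcyclohex-2-en-1-one A1, with its carbonyl as C1, its α-carbon as C10 and its β-carbon as C5. The diene is (3E)-2,5-bis(tert-butyldimethylsilyloxy)-3-methylpenta-1,3-diene A2.
- Forward key step: a chiral cationic oxazaborolidine Lewis acid would join A1 and A2 to the cis-fused adduct A3.
- For: all three stereocentres arise in one step. The cis fusion follows from the ring alkene, and an endo transition state places C11 next to the C1 carbonyl, that is trans to the angular methyl. On C9 this is stronger than the chosen route, which needs steps 7 to 10 to set that centre.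
- Against: A1 is an α-methyl enone whose β-carbon is flanked by the quaternary C4, one of the least reactive dienophile types. The activation it needs endangers the acid-labile silyloxydiene A2. A3 carries the ring A oxygen at C1, so a 1,3-carbonyl transposition to C3 is needed, and the C7 oxygen must still be removed.
- Comparison: the chosen strategy starts with the C3 oxygen and the C4 gem-dimethyl group in place and reaches its key precursor in five steps.

**Alternative 2: intramolecular Diels–Alder reaction of an acyclic triene.**
- Disconnection: both rings are cut at C5–C10 and C6–C7.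
- Forward key step: heating the triene ester A4 (diene C7=C8–C9=C10 with the ester on C9 and the tether cis to C8; dienophile C5=C6) would give the cis-fused conjugated ester A5.
- For: two rings and the C5/C10 pair form in one step. The C8=C9 ester can later be deconjugated with protonation of C9 from the convex face, the same hydrogen-last logic as here, so it is as strong on C9.
- Against: A4 needs a long linear synthesis with a geometrically defined tetrasubstituted alkene and a C3 stereocentre. The dienophile is unactivated and sits on a quaternary carbon. The inside substituent raises the energy of the reactive diene conformer, so forcing temperatures and hydrogen shifts are to be expected. Facial control comes only from the remote C3 silyloxy group, and C3 and C11 then both need redox adjustment.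
- Comparison: the chosen route is shorter and draws its absolute configuration from one catalytic step on a rigid bicycle.

**Alternative 3: reductive Michael desymmetrisation of a cyclohexadienone.**
- Disconnection: ring A is cut at C4–C5.
- Forward key step: a chiral bisphosphine copper hydride would reduce the isopropenyl ketone of dienone A6 to its C4 enolate, which adds to one enantiotopic arm of the dienone and gives the cis-fused enedione A7.
- For: A6 is achiral and simple. The quaternary C10 is present before the key step, and C5, C10, the gem-dimethyl group and the unprotected C3 ketone arise in one catalytic step. This is stronger than the chosen route in how early and how safely C10 is secured.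
- Against: A7 lacks C11 and the C8 methyl and carries oxygen at C7, not C8. C11 would have to come by conjugate addition to the C7(=O)–C8=C9 enone, which should occur on the convex face and give the wrong C9 epimer, with no neighbouring carbonyl left to correct it. Two ketones must be told apart and the C7 oxygen removed with the alkene left at C7=C8.
- Comparison: with oxygen at C8, the chosen route makes both C9 and C8 addressable from one functional group.

Key step: step 6

## Remarks on the chemistry

- In step 5 the catalyst is taken from the quinine series. Should it deliver the (4aR) enone, its pseudoenantiomer from quinidine is used instead.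
- In step 6 the hydroxymethyl group is drawn cis to the angular methyl, as expected for entry on the convex face. The route does not depend on this, because C9 is trigonal from 14 to 17 and is set in step 10.

## Steps

**Step 1**
Reactants: 1 6-methoxy-2-tetralone; 2 iodomethane
Product: 4 6-methoxy-1,1-dimethyl-2-tetralone, via 6-methoxy-1-methyl-2-tetralone 3 (not isolated)
Conditions: NaH (2.3 equiv), MeI (2.5 equiv), THF, 0 °C → rt
Reagents that add atoms: iodomethane (2), CI
Why: Twofold enolate C-alkylation at the benzylic α-carbon of a 2-tetralone, by far its most acidic position; after the second methylation no benzylic α-hydrogen is left, so the reaction should stop there.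

**Step 2**
Reactants: 4 6-methoxy-1,1-dimethyl-2-tetralone; 5 ethylene glycol
Product: 6 6-methoxy-1,1-dimethyl-2-tetralone ethylene ketal
Conditions: HOCH2CH2OH (5 equiv), p-TsOH·H2O (5 mol%), benzene, reflux, Dean–Stark trap
Reagents that add atoms: ethylene glycol (5), OCCO
Why: Acid-catalysed ketalisation driven by azeotropic removal of water; the dioxolane masks the future C3 ketone against reduction, amine condensation and all later organometallic steps.

**Step 3**
Reactants: 6 6-methoxy-1,1-dimethyl-2-tetralone ethylene ketal
Product: 7 2,2-ethylenedioxy-6-methoxy-1,1-dimethyl-1,2,3,4,5,8-hexahydronaphthalene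
Conditions: Li, NH3(l), THF, t-BuOH, −78 → −33 °C; then MeOH
Reagents that add atoms: none
Why: Birch reduction of the methoxyarene to its 2,5-dihydro derivative; the methoxy-bearing carbon and the two alkylated ring-fusion carbons stay trigonal, which gives the enol ether with the tetrasubstituted C5=C10 alkene, and the ketal is inert to dissolving metal.

**Step 4**
Reactants: 7 2,2-ethylenedioxy-6-methoxy-1,1-dimethyl-1,2,3,4,5,8-hexahydronaphthalene
Product: 8 5,5-dimethyl-6,6-ethylenedioxy-3,4,5,6,7,8-hexahydronaphthalen-2(1H)-one
Conditions: oxalic acid dihydrate, MeOH/H2O, rt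
Reagents that add atoms: water, O
Why: Mild acid hydrolysis of the methyl enol ether; a weak acid at room temperature should free the ketone without moving the double bond into conjugation and without opening the dioxolane.

**Step 5**
Reactants: 8 5,5-dimethyl-6,6-ethylenedioxy-3,4,5,6,7,8-hexahydronaphthalen-2(1H)-one
Product: 9 (4aS)-5,5-dimethyl-6,6-ethylenedioxy-4,4a,5,6,7,8-hexahydronaphthalen-2(3H)-one
Conditions: 9-amino-9-deoxy-epi-quinine (10 mol%), 2-nitrobenzoic acid (20 mol%), toluene, rt
Reagents that add atoms: none
Why: Amine-catalysed enantioselective isomerisation of a β,γ- to an α,β-unsaturated cyclohexenone: the primary amine condenses with the ketone, the dienamine is protonated at C5 by the protonated quinuclidine of the same catalyst, and hydrolysis releases the conjugated enone. The C5 stereocentre is set by this catalyst-controlled proton transfer, and the ketal keeps the second carbonyl away from the amine.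

**Step 6**
Reactants: 9 (4aS)-5,5-dimethyl-6,6-ethylenedioxy-4,4a,5,6,7,8-hexahydronaphthalen-2(3H)-one; 10 formaldehyde
Product: 12 (1S,4aS,8aS)-1-(hydroxymethyl)-5,5,8a-trimethyl-6,6-ethylenedioxy-octahydronaphthalen-2(1H)-one, via lithium C8–C9 enolate 11 (not isolated)
Conditions: Me2CuLi (from MeLi and CuBr·SMe2, 1.5 equiv), Et2O, −20 → 0 °C; then THF, −78 °C, CH2O (gas, from cracked paraformaldehyde); aq. NH4Cl, −78 °C
Reagents that add atoms: lithium dimethylcuprate, [Li+].C[Cu-]C (CH3 in 12, Li in 11); formaldehyde (10), C=O
Why: Conjugate addition of a lithium dialkylcuprate to a 2-octalone with capture of the regiodefined enolate by monomeric formaldehyde is the closest known reaction type. The cuprate forms a π-complex with the enone, oxidative addition gives a β-cuprio enolate with trivalent copper on C10, and reductive elimination forms the C10–CH3 bond and the lithium enolate 11, whose double bond lies only at C8–C9. No ring is closed. C10 is controlled by C5: the methyl group should enter syn to H5 and give the cis fusion, because the other face of C10 is 1,3-syn-axial to the axial methyl on C4, and cis delivery is also the inherent preference of octalones with hydrogen at C5. Formaldehyde then forms the C9–C11 bond by aldol addition; C9 is controlled by the ring fusion, and the electrophile should enter on the convex face, anti to the pseudoaxial C1 and away from ring A and the C4 methyls, which puts CH2OH cis to the new methyl. This C9 centre is not relied on, since it becomes trigonal in step 7 and is set again in step 10. The step needs 1,4- over 1,2-addition, which the soft cuprate secures, and a single hydroxymethylation at C9, which follows from the regiospecific enolate, the absence of a proton source and the cold quench.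

**Step 7**
Reactants: 12 (1S,4aS,8aS)-1-(hydroxymethyl)-5,5,8a-trimethyl-6,6-ethylenedioxy-octahydronaphthalen-2(1H)-one
Product: 14 (4aS,8aS)-5,5,8a-trimethyl-1-methylidene-6,6-ethylenedioxy-octahydronaphthalen-2(1H)-one, via C11 methanesulfonate 13 (not isolated)
Conditions: MsCl, Et3N, CH2Cl2, 0 °C; then DBU, rt
Reagents that add atoms: methanesulfonyl chloride, CS(=O)(=O)Cl (kept in 13 only)
Why: Sulfonylation of the primary alcohol and base-induced β-elimination through the C9 enolate give the α-methylene ketone; either C9 epimer of 12 converges on 14. The enone is used at once in step 8 to forestall hetero-Diels–Alder dimerisation.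

**Step 8**
Reactants: 14 (4aS,8aS)-5,5,8a-trimethyl-1-methylidene-6,6-ethylenedioxy-octahydronaphthalen-2(1H)-one
Product: 16 (4aS,8aS)-5,5,8a-trimethyl-1-methylidene-6,6-ethylenedioxy-1,4,4a,5,6,7,8,8a-octahydronaphthalen-2-yl trifluoromethanesulfonate, via potassium dienolate 15 (not isolated)
Conditions: KHMDS (1.1 equiv), THF, −78 °C; then PhNTf2, −78 → 0 °C
Reagents that add atoms: N-phenylbis(trifluoromethanesulfonimide), O=S(=O)(N(c1ccccc1)S(=O)(=O)C(F)(F)F)C(F)(F)F; potassium hexamethyldisilazide, C[Si](C)(C)[N-][Si](C)(C)C.[K+] (K in 15 only)
Why: Standard enol triflate synthesis by deprotonation and O-sulfonylation; C7 is the only position of 14 that can enolise, so the cross-conjugated dienolate and the C7=C8 triflate form regiospecifically.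

**Step 9**
Reactants: 16 (4aS,8aS)-5,5,8a-trimethyl-1-methylidene-6,6-ethylenedioxy-1,4,4a,5,6,7,8,8a-octahydronaphthalen-2-yl trifluoromethanesulfonate
Product: 17 (4aS,8aS)-2,5,5,8a-tetramethyl-1-methylidene-6,6-ethylenedioxy-1,4,4a,5,6,7,8,8a-octahydronaphthalene
Conditions: MeMgBr (1.5 equiv), Fe(acac)3 (5 mol%), THF/NMP, −30 → 0 °C
Reagents that add atoms: methylmagnesium bromide, C[Mg]Br
Why: Iron-catalysed Kumada-type cross-coupling of an alkenyl triflate with a methyl Grignard reagent replaces the C8 oxygen by methyl with the double bond fixed at C7=C8; the ketal is inert at this temperature.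

**Step 10**
Reactants: 17 (4aS,8aS)-2,5,5,8a-tetramethyl-1-methylidene-6,6-ethylenedioxy-1,4,4a,5,6,7,8,8a-octahydronaphthalene
Product: 19 [(1R,4aS,8aS)-2,5,5,8a-tetramethyl-6,6-ethylenedioxy-1,4,4a,5,6,7,8,8a-octahydronaphthalen-1-yl]methanol, via B-alkyl-9-borabicyclononane 18 (not isolated)
Conditions: 9-BBN (1.3 equiv), THF, 0 °C → rt; then NaOH, H2O2, 0 °C → rt
Reagents that add atoms: hydrogen peroxide, OO; 9-borabicyclo[3.3.1]nonane, [H]B1C2CCCC1CCC2 (kept in 18 only)
Why: Hydroboration–oxidation; the bulky dialkylborane adds boron to the terminal C11 of the 1,1-disubstituted alkene and leaves the trisubstituted ring alkene alone. Addition is syn, and hydrogen should reach C9 from the convex face, since the concave face is closed by the pseudoaxial C1, ring A and the C4 methyls; H9 therefore ends cis to H5 and the angular methyl, and C11 trans to that methyl.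

**Step 11**
Reactants: 19 [(1R,4aS,8aS)-2,5,5,8a-tetramethyl-6,6-ethylenedioxy-1,4,4a,5,6,7,8,8a-octahydronaphthalen-1-yl]methanol; 20 umbelliferone
Product: 21 7-{[(1R,4aS,8aS)-2,5,5,8a-tetramethyl-6,6-ethylenedioxy-1,4,4a,5,6,7,8,8a-octahydronaphthalen-1-yl]methoxy}-2H-chromen-2-one
Conditions: PPh3, DIAD, THF, 0 °C → rt
Reagents that add atoms: umbelliferone (20), Oc1ccc2ccc(=O)oc2c1
Why: Mitsunobu etherification of a primary alcohol with an acidic phenol under neutral conditions; C11 is not stereogenic and the lactone meets no nucleophile or base.

**Step 12**
Reactants: 21 7-{[(1R,4aS,8aS)-2,5,5,8a-tetramethyl-6,6-ethylenedioxy-1,4,4a,5,6,7,8,8a-octahydronaphthalen-1-yl]methoxy}-2H-chromen-2-one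
Product: 22 7-{[(1R,4aS,8aS)-2,5,5,8a-tetramethyl-6-oxo-1,4,4a,5,6,7,8,8a-octahydronaphthalen-1-yl]methoxy}-2H-chromen-2-one
Conditions: 2 M aq. HCl/THF (1:4), rt
Reagents that add atoms: water, O
Why: Acid-catalysed ketal hydrolysis; dilute acid at room temperature should leave the trisubstituted alkene, the aryl ether and the lactone untouched, and no stereocentre is enolisable towards the new ketone.

## Compound list

1 | 6-methoxy-2-tetralone (6-methoxy-3,4-dihydronaphthalen-2(1H)-one) | COc1ccc2CC(=O)CCc2c1 | starting material
2 | iodomethane | CI | starting material
3 | 6-methoxy-1-methyl-2-tetralone (racemic) | COc1ccc2c(c1)CCC(=O)C2C | intermediate (not isolated)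
4 | 6-methoxy-1,1-dimethyl-2-tetralone | COc1ccc2c(c1)CCC(=O)C2(C)C | intermediate
5 | ethylene glycol | OCCO | starting material
6 | 6-methoxy-1,1-dimethyl-2-tetralone ethylene ketal (6'-methoxy-1',1'-dimethyl-3',4'-dihydro-1'H-spiro[1,3-dioxolane-2,2'-naphthalene]) | COc1ccc2c(c1)CCC1(OCCO1)C2(C)C | intermediate
7 | 2,2-ethylenedioxy-6-methoxy-1,1-dimethyl-1,2,3,4,5,8-hexahydronaphthalene | COC1=CCC2=C(C1)CCC1(OCCO1)C2(C)C | intermediate
8 | 5,5-dimethyl-6,6-ethylenedioxy-3,4,5,6,7,8-hexahydronaphthalen-2(1H)-one (β,γ-enone, C5=C10 in drimane numbering) | O=C1CCC2=C(C1)CCC1(OCCO1)C2(C)C | intermediate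
9 | (4aS)-5,5-dimethyl-6,6-ethylenedioxy-4,4a,5,6,7,8-hexahydronaphthalen-2(3H)-one | O=C1CC[C@@H]2C(C)(C)C3(OCCO3)CCC2=C1 | intermediate
10 | formaldehyde (monomer, from paraformaldehyde) | C=O | starting material
11 | lithium C8–C9 enolate of the cis-fused 10-methyl ketone (H5 and angular methyl cis) | [Li]OC=1CC[C@@H]2C(C)(C)C3(OCCO3)CC[C@]2(C)C=1 | intermediate (not isolated)
12 | (1S,4aS,8aS)-1-(hydroxymethyl)-5,5,8a-trimethyl-6,6-ethylenedioxy-octahydronaphthalen-2(1H)-one (cis-fused; CH2OH cis to the angular methyl) | O=C1CC[C@@H]2C(C)(C)C3(OCCO3)CC[C@]2(C)[C@H]1CO | intermediate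
13 | methanesulfonate of 12 at the C11 oxygen | O=C1CC[C@@H]2C(C)(C)C3(OCCO3)CC[C@]2(C)[C@H]1COS(C)(=O)=O | intermediate (not isolated)
14 | (4aS,8aS)-5,5,8a-trimethyl-1-methylidene-6,6-ethylenedioxy-octahydronaphthalen-2(1H)-one (cis-fused α-methylene ketone) | O=C1CC[C@@H]2C(C)(C)C3(OCCO3)CC[C@]2(C)C1=C | intermediate
15 | potassium C7–C8 dienolate of 14 | [K]OC1=CC[C@@H]2C(C)(C)C3(OCCO3)CC[C@]2(C)C1=C | intermediate (not isolated)
16 | (4aS,8aS)-5,5,8a-trimethyl-1-methylidene-6,6-ethylenedioxy-1,4,4a,5,6,7,8,8a-octahydronaphthalen-2-yl trifluoromethanesulfonate | FC(F)(F)S(=O)(=O)OC1=CC[C@@H]2C(C)(C)C3(OCCO3)CC[C@]2(C)C1=C | intermediate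
17 | (4aS,8aS)-2,5,5,8a-tetramethyl-1-methylidene-6,6-ethylenedioxy-1,4,4a,5,6,7,8,8a-octahydronaphthalene (cis-fused 7,9(11)-diene) | CC1=CC[C@@H]2C(C)(C)C3(OCCO3)CC[C@]2(C)C1=C | intermediate
18 | B-alkyl-9-borabicyclo[3.3.1]nonane with boron on C11 (H9 cis to the angular methyl) | CC1=CC[C@@H]2C(C)(C)C3(OCCO3)CC[C@]2(C)[C@@H]1CB1C2CCCC1CCC2 | intermediate (not isolated)
19 | [(1R,4aS,8aS)-2,5,5,8a-tetramethyl-6,6-ethylenedioxy-1,4,4a,5,6,7,8,8a-octahydronaphthalen-1-yl]methanol (cis-fused; CH2OH trans to the angular methyl) | CC1=CC[C@@H]2C(C)(C)C3(OCCO3)CC[C@]2(C)[C@@H]1CO | intermediate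
20 | umbelliferone (7-hydroxy-2H-chromen-2-one) | Oc1ccc2ccc(=O)oc2c1 | starting material
21 | 7-{[(1R,4aS,8aS)-2,5,5,8a-tetramethyl-6,6-ethylenedioxy-1,4,4a,5,6,7,8,8a-octahydronaphthalen-1-yl]methoxy}-2H-chromen-2-one | CC1=CC[C@@H]2C(C)(C)C3(OCCO3)CC[C@]2(C)[C@@H]1COc1ccc2ccc(=O)oc2c1 | intermediate
22 | 7-{[(1R,4aS,8aS)-2,5,5,8a-tetramethyl-6-oxo-1,4,4a,5,6,7,8,8a-octahydronaphthalen-1-yl]methoxy}-2H-chromen-2-one | CC1=CC[C@@H]2C(C)(C)C(=O)CC[C@]2(C)[C@@H]1COc1ccc2ccc(=O)oc2c1 | target

## Step count and least certain steps

Total: 12 steps. Longest linear sequence: 12 steps, from 1 to 22; compounds 2, 5, 10 and 20 are commercial and enter directly.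

**Step 6 (key step).** The likeliest failure is slow conjugate addition at the fully substituted C10, which is flanked by C5 and its quaternary neighbour C4, so that 1,2-addition or plain enolisation of 9 competes. The second danger is in the trapping: proton transfer between the aldolate and unreacted enolate, a second hydroxymethylation at C7, or retro-aldol loss on work-up. The fallback sets out from 9 and separates the two bond formations. Addition of lithium dimethylcuprate in the presence of Me3SiCl in THF at −78 °C, which accelerates the addition and captures the enolate as it forms, should give the trimethylsilyl enol ether F1 as an isolable compound. F1 is then hydroxymethylated in a Mukaiyama aldol reaction with aqueous formaldehyde and catalytic Yb(OTf)3 in THF. This returns to the route at 12.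

**Step 10.** The risk is erosion or reversal of facial selectivity. If ring B of 17 reacts through the conformer with the angular methyl pseudoaxial, the methyl and not C1 screens C9, and hydrogen is delivered to the concave face. The same bias would then govern the aldol of step 6, so the fallback takes C9 from that step. It sets out from 9. The aldol would give the C9 epimer of 12 with CH2OH trans to the angular methyl, hydroxy ketone F2. F2 is silylated (TBSCl, imidazole, DMF) to silyl ether F3. F3 is converted at the kinetically favoured C7 into enol triflate F4 (KHMDS, PhNTf2, THF, −78 °C). F4 is coupled with MeMgBr and Fe(acac)3 to the C7=C8 alkene F5. F5 is desilylated with TBAF in THF. The fallback comes back to the route at 19. Whichever face of C9 is the open one, one of the two sequences should therefore deliver 19.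

**Step 5.** Enantiofacial discrimination in the proton transfer to C5 may be poor, because the protonated carbon lies next to the bulky quaternary C4, and partial racemisation of 9 through its own dienamine is possible. The fallback sets out from 8. Isomerisation with DBU in CH2Cl2 gives the racemic enone F6, which is resolved by preparative chromatography on a polysaccharide chiral stationary phase. The (4aS) enantiomer is 9, where the route is rejoined, and the (4aR) enantiomer F7 is set aside.

**Step 8.** The amide base may add to the exposed exocyclic methylene of 14, or the dienolate may add to unreacted 14, which starts oligomerisation; 14 may also dimerise before it is used. The fallback sets out from 14 and avoids any enolate. O-Triflation with Tf2O and 2,6-di-tert-butyl-4-methylpyridine in CH2Cl2 at 0 °C activates the carbonyl electrophilically, and loss of the only available α-proton at C7 gives the dienyl triflate. It returns to the route at 16 and makes no new compound.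

**Step 11.** Displacement at C11 may be slow because the carbinol carbon is β-branched and next to the quaternary C10, so that the activated alcohol is diverted to elimination or to alkylated hydrazide. The fallback sets out from 19 and forms the aryl–oxygen bond instead of the C11–O bond. Palladium-catalysed C–O coupling of 19 with 7-bromocoumarin ([Pd(allyl)Cl]2, a bulky biaryl di-tert-butylphosphine, Cs2CO3, toluene, 90 °C) comes back to the route at 21 and makes no new compound.

## Further compounds

F1 | step 6 | trimethylsilyl C8–C9 enol ether of the cis-fused 10-methyl ketone | C[Si](C)(C)OC=1CC[C@@H]2C(C)(C)C3(OCCO3)CC[C@]2(C)C=1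
F2 | step 10 | (1R,4aS,8aS)-1-(hydroxymethyl)-5,5,8a-trimethyl-6,6-ethylenedioxy-octahydronaphthalen-2(1H)-one (C9 epimer of 12, CH2OH trans to the angular methyl) | O=C1CC[C@@H]2C(C)(C)C3(OCCO3)CC[C@]2(C)[C@@H]1CO
F3 | step 10 | tert-butyldimethylsilyl ether of F2 | O=C1CC[C@@H]2C(C)(C)C3(OCCO3)CC[C@]2(C)[C@@H]1CO[Si](C)(C)C(C)(C)C
F4 | step 10 | C7=C8 enol trifluoromethanesulfonate of F3 | FC(F)(F)S(=O)(=O)OC1=CC[C@@H]2C(C)(C)C3(OCCO3)CC[C@]2(C)[C@@H]1CO[Si](C)(C)C(C)(C)C
F5 | step 10 | tert-butyldimethylsilyl ether of 19 | CC1=CC[C@@H]2C(C)(C)C3(OCCO3)CC[C@]2(C)[C@@H]1CO[Si](C)(C)C(C)(C)C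
F6 | step 5 | racemic 5,5-dimethyl-6,6-ethylenedioxy-4,4a,5,6,7,8-hexahydronaphthalen-2(3H)-one | O=C1CCC2C(C)(C)C3(OCCO3)CCC2=C1
F7 | step 5 | (4aR)-5,5-dimethyl-6,6-ethylenedioxy-4,4a,5,6,7,8-hexahydronaphthalen-2(3H)-one | O=C1CC[C@H]2C(C)(C)C3(OCCO3)CCC2=C1
F0 | step 8 | none | none
F0 | step 11 | none | none
A1 | alternative 1 | 2,4,4-trimethylcyclohex-2-en-1-one | CC1=CC(C)(C)CCC1=O
A2 | alternative 1 | (3E)-2,5-bis(tert-butyldimethylsilyloxy)-3-methylpenta-1,3-diene | C=C(O[Si](C)(C)C(C)(C)C)/C(C)=C/CO[Si](C)(C)C(C)(C)C
A3 | alternative 1 | cis-fused Diels–Alder adduct with C1 ketone, C7 silyl enol ether and C11 silyl ether (C11 trans to the angular methyl) | CC1=C(O[Si](C)(C)C(C)(C)C)C[C@@H]2C(C)(C)CCC(=O)[C@]2(C)[C@@H]1CO[Si](C)(C)C(C)(C)C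
A4 | alternative 2 | methyl (2E,6S)-6-(tert-butyldimethylsilyloxy)-3,7,7-trimethyl-2-(prop-1-en-2-yl)nona-2,8-dienoate | C=C(C)/C(C(=O)OC)=C(/C)CC[C@H](O[Si](C)(C)C(C)(C)C)C(C)(C)C=C
A5 | alternative 2 | cis-fused C8=C9 conjugated methyl ester with C3 silyl ether | COC(=O)C1=C(C)CC[C@@H]2C(C)(C)[C@@H](O[Si](C)(C)C(C)(C)C)CC[C@]12C
A6 | alternative 3 | 4-methyl-4-(4-methyl-3-oxopent-4-en-1-yl)cyclohexa-2,5-dien-1-one | CC(=C)C(=O)CCC1(C)C=CC(=O)C=C1
A7 | alternative 3 | cis-fused 4a,8,8-trimethyl-4a,5,6,8a-tetrahydronaphthalene-2,7(1H,8H)-dione (C3 and C7 ketones, C8=C9 alkene in drimane numbering) | O=C1C=C[C@@]2(C)CCC(=O)C(C)(C)[C@H]2C1
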